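**Plan**

Numbering (daucane): C1 = ring-fusion C(CH3), its methyl is C15; C2, C3 = CH2; C4 = C(OH)(i-Pr); C5 = ring-fusion CH; C6 = CH–O-aroyl; C7 = CH2; C8(CH3)=C9H; C10 = CH–O-isovaleryl; α is the face of C15.
Cuts, backwards: both ester C–O bonds; then C6–OH, C5–H and C4–OH back to a 4β,5β-epoxy-6-ketone and on to a C4=C5 alkene with a 6β-hydroxyl; then the C8(CH3)=C9–C10(OH) unit back, by a 1,3-oxidative transposition and loss of C14, to the enone C8(=O)–C9=C10.
Structural feature used: in the seven-membered ring the two-carbon unit C10–C1 lies between the vinylic C9 and the ring-fusion C5, so joining C5 to C9 turns that ring into a cyclopentanone (C5–C6–C7–C8–C9) fused to a cyclobutane (C5–C1–C10–C9); this cyclobutane is cut at C9–C10 and C1–C5 into a cyclopentenone C5=C9 and a chloroalkene C1=C10 held three atoms apart by C4–C3–C2, and C4–C5 is cut into a vinyllithium and a ketone.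
Forward: the cyclopentenone ring comes from the chiral pool; one photochemical step closes the cyclopentane (C1–C5) and the cyclobutane (C9–C10); a radical formed at C4 then breaks C5–C9 and opens the seven-membered ring of the hydroazulene.
Stereochemistry: the stereocenter of (R)-4-silyloxycyclopentenone is relayed by Luche reduction to a 6β-silyl ether, which steers the photocycloaddition and fixes C1; C15 then controls hydride delivery at C10, the 6β-hydroxyl directs the epoxidation that sets C4, and C5 and C6 follow from protonation and hydride delivery on the face away from C15 and the isopropyl group.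
Helpers: the C10 chloride (leaving group), the C4 oxalate (radical precursor) and the 6β-silyl ether (facial control) are all removed later; C4, the chloroalkene geometry and C10 are carried as mixtures until the fragmentation makes them trigonal, so their SMILES leave these centres open.

Key step: step 9

Remark: (R)-4-(tert-butyldimethylsilyloxy)cyclopent-2-en-1-one and 4-(tert-butyldimethylsilyloxy)benzoic acid are taken as commercial starting materials.

**Route**

Step 1
Reactants: 1 isobutyraldehyde (2-methylpropanal); 2 methyl vinyl ketone (but-3-en-2-one)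
Product: 3 6-methylheptane-2,5-dione
Conditions: 3-benzyl-5-(2-hydroxyethyl)-4-methylthiazolium chloride (10 mol %), Et3N, EtOH, 80 °C
Reagents that add atoms: none
Why: Stetter reaction, in which the thiazolium-derived acyl anion equivalent of 1 adds 1,4 to 2 and gives the 1,4-diketone that holds C11–C4–C3–C2–C1–C15 in the right order, with no stereocenter formed.

Step 2
Reactants: 3 6-methylheptane-2,5-dione
Product: 4 7-chloro-2,6-dimethylhept-6-en-3-one (E/Z mixture)
Conditions: Ph3P(CH2Cl)Cl, NaN(SiMe3)2, THF, −78 → 23 °C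
Reagents that add atoms: (chloromethyl)triphenylphosphonium chloride, ClC[P+](c1ccccc1)(c1ccccc1)c1ccccc1.[Cl-]
Why: Wittig chloromethylenation, in which the ylide should take the unhindered methyl ketone (C1) and leave the α-branched isopropyl ketone (C4), so that C10 arrives as a vinylic CHCl whose chloride later serves as a leaving group; the alkene geometry is irrelevant.

Step 3
Reactants: 5 (R)-4-(tert-butyldimethylsilyloxy)cyclopent-2-en-1-one
Product: 6 (R)-4-(tert-butyldimethylsilyloxy)-2-iodocyclopent-2-en-1-one
Conditions: I2, pyridine, CH2Cl2, 0 → 23 °C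
Reagents that add atoms: iodine, I-I
Why: α-iodination of an enone by conjugate addition of pyridine, iodination of the enolate and elimination, which leaves the silyloxy stereocenter untouched.

Step 4
Reactants: 6 (R)-4-(tert-butyldimethylsilyloxy)-2-iodocyclopent-2-en-1-one
Product: 7 (1S,4R)-4-(tert-butyldimethylsilyloxy)-2-iodocyclopent-2-en-1-ol
Conditions: NaBH4, CeCl3·7H2O, MeOH, −78 °C
Reagents that add atoms: none
Why: Luche 1,2-reduction, in which hydride enters anti to the silyloxy group, so the new carbinol (the later C6) is cis to it and the stereochemical information is relayed from the carbon that will become the C8 ketone.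

Step 5
Reactants: 7 (1S,4R)-4-(tert-butyldimethylsilyloxy)-2-iodocyclopent-2-en-1-ol
Product: 8 (3R,5S)-3-(tert-butyldimethylsilyloxy)-1-iodo-5-(triisopropylsilyloxy)cyclopent-1-ene
Conditions: i-Pr3SiOSO2CF3, 2,6-lutidine, CH2Cl2, 0 °C
Reagents that add atoms: triisopropylsilyl trifluoromethanesulfonate, CC(C)[Si](C(C)C)(C(C)C)OS(=O)(=O)C(F)(F)F
Why: silylation of the secondary alcohol, which places on the future C6 a bulky, robust ether that can be told apart from the tert-butyldimethylsilyl ether and will shield one enone face in step 9.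

Step 6
Reactants: 8 (3R,5S)-3-(tert-butyldimethylsilyloxy)-1-iodo-5-(triisopropylsilyloxy)cyclopent-1-ene; 4 7-chloro-2,6-dimethylhept-6-en-3-one
Product: 11 7-chloro-3-[(3R,5S)-3-(tert-butyldimethylsilyloxy)-5-(triisopropylsilyloxy)cyclopent-1-en-1-yl]-2,6-dimethylhept-6-en-3-yl methyl oxalate, via vinyllithium 9 (not isolated), via lithium alkoxide 10 (not isolated)
Conditions: t-BuLi (2 equiv), Et2O, −78 °C; 4, −78 °C; ClC(O)CO2Me, −78 → 0 °C
Reagents that add atoms: methyl chlorooxoacetate, COC(=O)C(Cl)=O
Why: iodine–lithium exchange, 1,2-addition of the vinyllithium to the ketone of 4 (the vinyl chloride is inert) and O-acylation of the hindered tertiary alkoxide in the same flask form the C4–C5 bond and the radical precursor, and the carbinol centre C4 forms as both epimers, which is accepted because it becomes trigonal in step 11.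

Step 7
Reactants: 11 the bis-silyl methyl oxalate
Product: 12 7-chloro-3-[(3R,5S)-3-hydroxy-5-(triisopropylsilyloxy)cyclopent-1-en-1-yl]-2,6-dimethylhept-6-en-3-yl methyl oxalate
Conditions: HF·pyridine, pyridine, THF, 0 → 23 °C
Reagents that add atoms: none
Why: selective desilylation, in which the less hindered secondary tert-butyldimethylsilyl ether is cleaved while the triisopropylsilyl ether next to the fully substituted alkene carbon and the oxalate should survive buffered HF.

Step 8
Reactants: 12 the allylic alcohol
Product: 13 7-chloro-2,6-dimethyl-3-[(5S)-3-oxo-5-(triisopropylsilyloxy)cyclopent-1-en-1-yl]hept-6-en-3-yl methyl oxalate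
Conditions: MnO2, CH2Cl2, 23 °C
Reagents that add atoms: none
Why: allylic oxidation with MnO2 gives the cyclopentenone (C8 ketone, C9 α-carbon, C5 β-carbon) that carries the tether on its β-carbon and the silyl ether on C6 next to it.

Step 9
Reactants: 13 the enone with the tethered chloroalkene
Product: 14 10-chloro-8-oxo-6β-(triisopropylsilyloxy)-14-nor-5,9-cyclodaucan-4-yl methyl oxalate (cyclobutane C5–C1–C10–C9 on the β face; C4 and C10 epimers)
Conditions: hν (350 nm), degassed CH2Cl2 (0.01 mol/L), 0 °C
Reagents that add atoms: none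
Why: n→π* excitation and intersystem crossing give the triplet enone, whose β-carbon C5 bonds first to the internal alkene carbon C1 (5-exo closure of the cyclopentane C1–C5 through the three-atom tether C4–C3–C2, the rule of five), leaving a 1,4-biradical (α-keto radical at C9, α-chloro radical at C10) that closes the cyclobutane C5–C1–C10–C9 by radical recombination after spin inversion, which gives the straight and not the crossed adduct. The closest known reaction type is the intramolecular enone–alkene [2+2] photocycloaddition of 3-(pent-4-enyl)cyclopent-2-enones. The quaternary centres C1 and C5 and the methine C9 are fixed relative to each other by the obligatory cis fusion of both five-membered rings to the cyclobutane, and their absolute sense by approach of the tether to the enone face anti to the triisopropylsilyloxy group on C6. C10 forms without control and C4 is a preset mixture, which is tolerated because both become trigonal in step 11. The step needs straight regioselectivity and facial selectivity, the first secured by the tether length and the second by the bulky silyl ether on the ring carbon next to C5.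

Step 10
Reactants: 14 the tricyclic methyl oxalate
Product: 15 cesium 10-chloro-8-oxo-6β-(triisopropylsilyloxy)-14-nor-5,9-cyclodaucan-4-yl oxalate
Conditions: CsOH·H2O (1.0 equiv), THF/H2O, 0 °C
Reagents that add atoms: cesium hydroxide, [Cs+].[OH-]
Why: saponification with one equivalent of hydroxide should take the unhindered, highly electrophilic methyl ester of the mixed oxalate and leave the hindered tertiary ester, giving the cesium oxalate salt.

Step 11
Reactants: 15 the cesium oxalate
Product: 17 6β-(triisopropylsilyloxy)-14-nordauca-4,9-dien-8-one, via cesium enolate 16 (not isolated)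
Conditions: [Ir(dF(CF3)ppy)2(dtbbpy)]PF6 (1 mol %), DME/DMF (3:1), H2O (10 equiv), blue LEDs, 40 °C
Reagents that add atoms: none
Why: Proposed new method: the excited iridium photocatalyst should oxidise the oxalate carboxylate, loss of two CO2 gives the tertiary C4 radical, whose half-filled orbital overlaps with the strained cyclobutane bond C5–C9 (exocyclic to the cyclopentane that holds C4) and not with the ring bond C5–C1, so β-scission opens the seven-membered ring, forms the tetrasubstituted C4=C5 alkene and leaves an α-keto radical at C9 that the reduced photocatalyst turns into the C8 enolate 16, which expels chloride from C10 (E1cB) to give the enone C8(=O)–C9=C10 in an overall redox-neutral process; the closest known reaction types are the visible-light photoredox deoxygenation of tertiary cesium oxalates that ends with reduction of an α-carbonyl radical and the tin hydride fragmentation of cyclobutylcarbinyl radicals in enone–alkene photoadducts; no stereocenter is formed and the C4 and C10 mixtures converge.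

Step 12
Reactants: 17 the dienone
Product: 18 6β-(triisopropylsilyloxy)dauca-4,9-dien-8-ol (C8 epimers)
Conditions: MeLi, Et2O, −78 °C; then H2O
Reagents that add atoms: methyllithium, [Li]C
Why: 1,2-addition of methyllithium to the enone carbonyl brings in C14, and the configuration of the tertiary carbinol C8 does not matter because it becomes trigonal in step 13.

Step 13
Reactants: 18 the tertiary allylic alcohol
Product: 19 6β-(triisopropylsilyloxy)dauca-4,8-dien-10-one
Conditions: C5H5NH[CrO3Cl] (pyridinium chlorochromate), 4 Å molecular sieves, CH2Cl2, 23 °C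
Reagents that add atoms: pyridinium chlorochromate, [O-][Cr](=O)(=O)Cl.c1cc[nH+]cc1
Why: Dauben–Babler oxidative 1,3-transposition, in which the chromate ester of the tertiary allylic alcohol undergoes a [3,3] shift to C10 and is oxidised there, which moves oxygen to C10 and sets the C8=C9 double bond with the methyl on C8.

Step 14
Reactants: 19 the transposed enone
Product: 20 6β-(triisopropylsilyloxy)dauca-4,8-dien-10α-ol
Conditions: NaBH4, CeCl3·7H2O, MeOH, −78 °C
Reagents that add atoms: none
Why: Luche 1,2-reduction of the enone, in which the C1–C15 bond on the neighbouring quaternary carbon stands roughly perpendicular to the carbonyl plane, so hydride should enter anti to C15 and place the C10 hydroxyl on the α face (10S).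

Step 15
Reactants: 20 the allylic alcohol
Product: 21 6β-(triisopropylsilyloxy)dauca-4,8-dien-10α-yl 3-methylbutanoate
Conditions: isovaleryl chloride, pyridine, DMAP (cat.), CH2Cl2, 0 → 23 °C
Reagents that add atoms: 3-methylbutanoyl chloride, CC(C)CC(Cl)=O
Why: DMAP-catalysed acylation of the only free hydroxyl installs the isovalerate of the target.

Step 16
Reactants: 21 the silyl ether ester
Product: 22 6β-hydroxydauca-4,8-dien-10α-yl 3-methylbutanoate
Conditions: Bu4NF, AcOH, THF, 0 → 23 °C
Reagents that add atoms: none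
Why: fluoride-mediated cleavage of the triisopropylsilyl ether under acetic acid buffering frees the 6β-allylic alcohol without touching the ester.

Step 17
Reactants: 22 the 6β-allylic alcohol
Product: 23 4β,5β-epoxy-6β-hydroxydauc-8-en-10α-yl 3-methylbutanoate
Conditions: VO(acac)2 (5 mol %), t-BuOOH, CH2Cl2, 0 → 23 °C
Reagents that add atoms: tert-butyl hydroperoxide, CC(C)(C)OO
Why: vanadium-catalysed hydroxyl-directed epoxidation, in which the peroxide bound to the 6β-alkoxide is delivered to the tetrasubstituted allylic C4=C5 alkene on the β face, which is also the face anti to C15, and so sets the C4–O stereocenter, while the homoallylic C8=C9 alkene should react much more slowly.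

Step 18
Reactants: 23 the epoxy alcohol
Product: 24 4β,5β-epoxy-6-oxodauc-8-en-10α-yl 3-methylbutanoate
Conditions: Pr4N[RuO4] (5 mol %), N-methylmorpholine N-oxide, 4 Å molecular sieves, CH2Cl2, 0 °C
Reagents that add atoms: none
Why: Ley–Griffith oxidation of the secondary epoxy alcohol under neutral conditions gives the α,β-epoxy ketone and removes the auxiliary 6β stereocenter.

Step 19
Reactants: 24 the epoxy ketone
Product: 26 4β,6α-dihydroxy-5βH-dauc-8-en-10α-yl 3-methylbutanoate, via hydroxy ketone 25 (not isolated)
Conditions: SmI2 (2.2 equiv), THF/MeOH, −90 °C; then NaBH4, −78 → −40 °C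
Reagents that add atoms: none
Why: SmI2 reductive opening of the α,β-epoxy ketone cleaves the C5–O bond, and the samarium enolate should be protonated at C5 on the β face because C15 and the now α isopropyl group block the other, which sets the trans ring fusion, and borohydride added to the cold mixture should then attack the C6 ketone from the same open face and give the 6α-alcohol before the β,γ-unsaturated ketone can isomerise.

Step 20
Reactants: 26 the diol ester; 27 4-(tert-butyldimethylsilyloxy)benzoic acid
Product: 28 4β-hydroxy-10α-(3-methylbutanoyloxy)-5βH-dauc-8-en-6α-yl 4-(tert-butyldimethylsilyloxy)benzoate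
Conditions: N,N'-dicyclohexylcarbodiimide, DMAP, CH2Cl2, 23 °C
Reagents that add atoms: none
Why: Steglich esterification should acylate the secondary C6 hydroxyl only, since the tertiary C4 hydroxyl is inert under these conditions.

Step 21
Reactants: 28 the silyl-protected diester
Product: 29 4β-hydroxy-10α-(3-methylbutanoyloxy)-5βH-dauc-8-en-6α-yl 4-hydroxybenzoate (CNP0086724.2)
Conditions: Bu4NF, AcOH, THF, 0 °C
Reagents that add atoms: none
Why: fluoride cleavage of the aryl silyl ether, which under acetic acid buffering is much faster than attack on the two esters, liberates the phenol and gives the target.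

**Compound list**

1 | isobutyraldehyde (2-methylpropanal) | CC(C)C=O | starting material
2 | methyl vinyl ketone (but-3-en-2-one) | CC(=O)C=C | starting material
3 | 6-methylheptane-2,5-dione | CC(C)C(=O)CCC(C)=O | intermediate
4 | 7-chloro-2,6-dimethylhept-6-en-3-one (E/Z mixture) | CC(C)C(=O)CCC(C)=CCl | intermediate
5 | (R)-4-(tert-butyldimethylsilyloxy)cyclopent-2-en-1-one | O=C1C=C[C@H](O[Si](C)(C)C(C)(C)C)C1 | starting material
6 | (R)-4-(tert-butyldimethylsilyloxy)-2-iodocyclopent-2-en-1-one | O=C1C(I)=C[C@H](O[Si](C)(C)C(C)(C)C)C1 | intermediate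
7 | (1S,4R)-4-(tert-butyldimethylsilyloxy)-2-iodocyclopent-2-en-1-ol (cis) | IC1=C[C@H](O[Si](C)(C)C(C)(C)C)C[C@@H]1O | intermediate
8 | (3R,5S)-3-(tert-butyldimethylsilyloxy)-1-iodo-5-(triisopropylsilyloxy)cyclopent-1-ene (cis) | IC1=C[C@H](O[Si](C)(C)C(C)(C)C)C[C@@H]1O[Si](C(C)C)(C(C)C)C(C)C | intermediate
9 | [(3R,5S)-3-(tert-butyldimethylsilyloxy)-5-(triisopropylsilyloxy)cyclopent-1-en-1-yl]lithium | [Li]C1=C[C@H](O[Si](C)(C)C(C)(C)C)C[C@@H]1O[Si](C(C)C)(C(C)C)C(C)C | intermediate
10 | lithium 7-chloro-3-[(3R,5S)-3-(tert-butyldimethylsilyloxy)-5-(triisopropylsilyloxy)cyclopent-1-en-1-yl]-2,6-dimethylhept-6-en-3-olate (C4 epimers, E/Z) | CC(C)C([O-])(CCC(C)=CCl)C1=C[C@H](O[Si](C)(C)C(C)(C)C)C[C@@H]1O[Si](C(C)C)(C(C)C)C(C)C.[Li+] | intermediate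
11 | 7-chloro-3-[(3R,5S)-3-(tert-butyldimethylsilyloxy)-5-(triisopropylsilyloxy)cyclopent-1-en-1-yl]-2,6-dimethylhept-6-en-3-yl methyl oxalate (C4 epimers, E/Z) | COC(=O)C(=O)OC(CCC(C)=CCl)(C(C)C)C1=C[C@H](O[Si](C)(C)C(C)(C)C)C[C@@H]1O[Si](C(C)C)(C(C)C)C(C)C | intermediate
12 | 7-chloro-3-[(3R,5S)-3-hydroxy-5-(triisopropylsilyloxy)cyclopent-1-en-1-yl]-2,6-dimethylhept-6-en-3-yl methyl oxalate (C4 epimers, E/Z) | COC(=O)C(=O)OC(CCC(C)=CCl)(C(C)C)C1=C[C@H](O)C[C@@H]1O[Si](C(C)C)(C(C)C)C(C)C | intermediate
13 | 7-chloro-2,6-dimethyl-3-[(5S)-3-oxo-5-(triisopropylsilyloxy)cyclopent-1-en-1-yl]hept-6-en-3-yl methyl oxalate (C4 epimers, E/Z) | COC(=O)C(=O)OC(CCC(C)=CCl)(C(C)C)C1=CC(=O)C[C@@H]1O[Si](C(C)C)(C(C)C)C(C)C | intermediate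
14 | 10-chloro-8-oxo-6β-(triisopropylsilyloxy)-14-nor-5,9-cyclodaucan-4-yl methyl oxalate (cyclobutane C5–C1–C10–C9; C4 and C10 epimers) | O=C1C[C@H](O[Si](C(C)C)(C(C)C)C(C)C)[C@]23[C@H]1C(Cl)[C@@]2(C)CCC3(OC(=O)C(=O)OC)C(C)C | intermediate
15 | cesium 10-chloro-8-oxo-6β-(triisopropylsilyloxy)-14-nor-5,9-cyclodaucan-4-yl oxalate (C4 and C10 epimers) | O=C1C[C@H](O[Si](C(C)C)(C(C)C)C(C)C)[C@]23[C@H]1C(Cl)[C@@]2(C)CCC3(OC(=O)C(=O)[O-])C(C)C.[Cs+] | intermediate
16 | cesium C8(O)=C9 enolate of 10-chloro-6β-(triisopropylsilyloxy)-14-nordauc-4-en-8-one (C10 epimers) | CC(C)C1=C2[C@@H](O[Si](C(C)C)(C(C)C)C(C)C)CC([O-])=CC(Cl)[C@@]2(C)CC1.[Cs+] | intermediate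
17 | 6β-(triisopropylsilyloxy)-14-nordauca-4,9-dien-8-one | CC(C)C1=C2[C@@H](O[Si](C(C)C)(C(C)C)C(C)C)CC(=O)C=C[C@@]2(C)CC1 | intermediate
18 | 6β-(triisopropylsilyloxy)dauca-4,9-dien-8-ol (C8 epimers) | CC(C)C1=C2[C@@H](O[Si](C(C)C)(C(C)C)C(C)C)CC(C)(O)C=C[C@@]2(C)CC1 | intermediate
19 | 6β-(triisopropylsilyloxy)dauca-4,8-dien-10-one | CC(C)C1=C2[C@@H](O[Si](C(C)C)(C(C)C)C(C)C)CC(C)=CC(=O)[C@@]2(C)CC1 | intermediate
20 | 6β-(triisopropylsilyloxy)dauca-4,8-dien-10α-ol | CC(C)C1=C2[C@@H](O[Si](C(C)C)(C(C)C)C(C)C)CC(C)=C[C@H](O)[C@@]2(C)CC1 | intermediate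
21 | 6β-(triisopropylsilyloxy)dauca-4,8-dien-10α-yl 3-methylbutanoate | CC(C)C1=C2[C@@H](O[Si](C(C)C)(C(C)C)C(C)C)CC(C)=C[C@H](OC(=O)CC(C)C)[C@@]2(C)CC1 | intermediate
22 | 6β-hydroxydauca-4,8-dien-10α-yl 3-methylbutanoate | CC(C)C1=C2[C@@H](O)CC(C)=C[C@H](OC(=O)CC(C)C)[C@@]2(C)CC1 | intermediate
23 | 4β,5β-epoxy-6β-hydroxydauc-8-en-10α-yl 3-methylbutanoate | CC(C)[C@]12O[C@]13[C@@H](O)CC(C)=C[C@H](OC(=O)CC(C)C)[C@@]3(C)CC2 | intermediate
24 | 4β,5β-epoxy-6-oxodauc-8-en-10α-yl 3-methylbutanoate | CC(C)[C@]12O[C@]13C(=O)CC(C)=C[C@H](OC(=O)CC(C)C)[C@@]3(C)CC2 | intermediate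
25 | 4β-hydroxy-6-oxo-5βH-dauc-8-en-10α-yl 3-methylbutanoate (trans-fused) | CC1=C[C@H](OC(=O)CC(C)C)[C@@]2(C)CC[C@](O)(C(C)C)[C@@H]2C(=O)C1 | intermediate
26 | 4β,6α-dihydroxy-5βH-dauc-8-en-10α-yl 3-methylbutanoate | CC1=C[C@H](OC(=O)CC(C)C)[C@@]2(C)CC[C@](O)(C(C)C)[C@@H]2[C@H](O)C1 | intermediate
27 | 4-(tert-butyldimethylsilyloxy)benzoic acid | CC(C)(C)[Si](C)(C)Oc1ccc(cc1)C(=O)O | starting material
28 | 4β-hydroxy-10α-(3-methylbutanoyloxy)-5βH-dauc-8-en-6α-yl 4-(tert-butyldimethylsilyloxy)benzoate | CC1=C[C@H](OC(=O)CC(C)C)[C@@]2(C)CC[C@](O)(C(C)C)[C@@H]2[C@H](OC(=O)c2ccc(O[Si](C)(C)C(C)(C)C)cc2)C1 | intermediate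
29 | 4β-hydroxy-10α-(3-methylbutanoyloxy)-5βH-dauc-8-en-6α-yl 4-hydroxybenzoate (CNP0086724.2) | CC1=C[C@H](OC(=O)CC(C)C)[C@@]2(C)CC[C@](O)(C(C)C)[C@@H]2[C@H](OC(=O)c2ccc(O)cc2)C1 | target

**Step count and risks**

Total steps: 21. Longest linear sequence: 19 steps (5 to 29, steps 3–21); the two-step branch to 4 joins in step 6.

The three steps most likely to fail:

Step 11 (bears the label "Proposed new method:"). The C4 radical may be quenched by hydrogen abstraction or back electron transfer before the cyclobutane opens, or the ring may open at C5–C1 instead of C5–C9. The fallback uses known tin hydride chemistry and sets out from 14. Heating 14 with Bu3SnH and azobisisobutyronitrile in toluene at 110 °C, with slow addition of the hydride (Barton–McCombie-type deoxygenation of a tertiary methyl oxalate), should generate the same C4 radical in a chain process. Ring opening and hydrogen transfer to C9 should give 10-chloro-6β-(triisopropylsilyloxy)-14-nordauc-4-en-8-one F1. Et3N in CH2Cl2 then eliminates HCl from F1 (E1cB), and the sequence comes back to the route at 17.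

Step 9. The oxalate ester may quench the triplet or decompose under irradiation, addition to the chloroalkene may be slow, or the bulky oxalate may erode facial control. The fallback moves the radical precursor behind the cycloaddition and sets out from 8 (with 4). The vinyllithium 9 is added to 4 and quenched with water to give the tertiary alcohol 7-chloro-3-[(3R,5S)-3-(tert-butyldimethylsilyloxy)-5-(triisopropylsilyloxy)cyclopent-1-en-1-yl]-2,6-dimethylhept-6-en-3-ol F2. HF·pyridine then gives the diol (1R,4S)-3-(7-chloro-3-hydroxy-2,6-dimethylhept-6-en-3-yl)-4-(triisopropylsilyloxy)cyclopent-2-en-1-ol F3, and MnO2 gives the hydroxy enone (4S)-3-(7-chloro-3-hydroxy-2,6-dimethylhept-6-en-3-yl)-4-(triisopropylsilyloxy)cyclopent-2-en-1-one F4. Irradiation of F4, now without the oxalate chromophore, should give the photoadduct alcohol 10-chloro-4-hydroxy-6β-(triisopropylsilyloxy)-14-nor-5,9-cyclodaucan-8-one F5. Acylation of F5 with methyl chlorooxoacetate, DMAP and pyridine comes back to the route at 14.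

Step 17. Oxygen transfer to the hindered tetrasubstituted alkene may be so slow that the C8=C9 alkene competes, or the Lewis-acidic vanadium may open the epoxy alcohol. The fallback replaces the directed electrophilic epoxidation by a nucleophilic one and sets out from 22. Oxidation with Pr4N[RuO4] and N-methylmorpholine N-oxide gives the enone 6-oxodauca-4,8-dien-10α-yl 3-methylbutanoate F6. Weitz–Scheffer epoxidation of F6 with t-BuOOH and DBU in CH2Cl2, on the face anti to C15, comes back to the route at 24.

**Further compounds**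

F1 | step 11 | 10-chloro-6β-(triisopropylsilyloxy)-14-nordauc-4-en-8-one (C10 epimers) | CC(C)C1=C2[C@@H](O[Si](C(C)C)(C(C)C)C(C)C)CC(=O)CC(Cl)[C@@]2(C)CC1
F2 | step 9 | 7-chloro-3-[(3R,5S)-3-(tert-butyldimethylsilyloxy)-5-(triisopropylsilyloxy)cyclopent-1-en-1-yl]-2,6-dimethylhept-6-en-3-ol (C4 epimers, E/Z) | CC(C)C(O)(CCC(C)=CCl)C1=C[C@H](O[Si](C)(C)C(C)(C)C)C[C@@H]1O[Si](C(C)C)(C(C)C)C(C)C
F3 | step 9 | (1R,4S)-3-(7-chloro-3-hydroxy-2,6-dimethylhept-6-en-3-yl)-4-(triisopropylsilyloxy)cyclopent-2-en-1-ol (C4 epimers, E/Z) | CC(C)C(O)(CCC(C)=CCl)C1=C[C@H](O)C[C@@H]1O[Si](C(C)C)(C(C)C)C(C)C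
F4 | step 9 | (4S)-3-(7-chloro-3-hydroxy-2,6-dimethylhept-6-en-3-yl)-4-(triisopropylsilyloxy)cyclopent-2-en-1-one (C4 epimers, E/Z) | CC(C)C(O)(CCC(C)=CCl)C1=CC(=O)C[C@@H]1O[Si](C(C)C)(C(C)C)C(C)C
F5 | step 9 | 10-chloro-4-hydroxy-6β-(triisopropylsilyloxy)-14-nor-5,9-cyclodaucan-8-one (C4 and C10 epimers) | O=C1C[C@H](O[Si](C(C)C)(C(C)C)C(C)C)[C@]23[C@H]1C(Cl)[C@@]2(C)CCC3(O)C(C)C
F6 | step 17 | 6-oxodauca-4,8-dien-10α-yl 3-methylbutanoate | CC(C)C1=C2C(=O)CC(C)=C[C@H](OC(=O)CC(C)C)[C@@]2(C)CC1
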